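**Retrosynthetic overview**

1. α-Onocerin 16 (C2-symmetric) ⇒ twofold Wittig methylenation of diketone 15 ⇒ reductive tail-to-tail hydrodimerization (C11–C12 bond) of two molecules of bicyclic enone 13.
2. Ring A of 13 ⇒ one-pot two-carbon annulation of the monocyclic ring B building block 6 (tertiary C4 boronic ester plus neopentyl C1 iodide) with a vinylidene unit: C3–C4 by 1,2-metallate shift, C1–C2 by 6-endo radical cyclization, then C–B → 3β-OH.
3. Feature that allows it: in ring A the carbinol C3 lies between quaternary C4 (CMe2, a tertiary alkyl that can migrate from boron) and the C2–C1 ethano unit ending at neopentyl C1 on quaternary C10 (a primary radical with no β-hydrogen); C5 and C10 of ring B hold both termini trans-diequatorial.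
4. 6 ⇐ (1R,5R)-verbenone 1: cyclopropanation brings in C1 anti to the CMe2 bridge (sets C10), cyclobutane cleavage frees C4, and reopening of the cyclopropyl ketone gives C1–I and the C8=C9 silyl enol ether.
5. Order of ring formation: ring B (the six-membered ring of verbenone), ring A (step 5), then union of the two bicyclic halves.

Key step: step 5

Assumption: locants follow the terpenoid numbering of one half (ring A: C1–C5 and C10; ring B: C5–C10; C11 on C9), and commercial (+)-verbenone is taken as the (1R,5R) enantiomer.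

**Route**

Step 1
Reactants: 1 (1R,5R)-(+)-verbenone
Product: 2 2,7,7-trimethyltricyclo[4.1.1.0(2,4)]octan-5-one (cyclopropane CH2 anti to the CMe2 bridge)
Conditions: Me3S(O)I, NaH, DMSO, rt → 50 °C
Reagents that add atoms: trimethylsulfoxonium iodide, C[S+](C)(C)=O.[I-]
Why: Corey–Chaykovsky cyclopropanation, in which the sulfoxonium ylide should add 1,4 to the enone from the face anti to the gem-dimethyl bridge and close the three-membered ring, so that quaternary C10 is set with the new CH2 (C1) trans to the future C4.

Step 2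
Reactants: 2 2,7,7-trimethyltricyclo[4.1.1.0(2,4)]octan-5-one
Product: 4 (1S,5S,6S)-6-methyl-5-(prop-1-en-2-yl)bicyclo[4.1.0]heptan-2-one, via diiodo ketone 3 (not isolated)
Conditions: Me3SiI, MeOH, CH2Cl2, 0 °C → rt; then t-BuOK, THF, 0 °C → rt
Reagents that add atoms: none
Why: Hydrogen iodide made in the flask should add across both ketone-activated strained bonds (homoconjugate opening of the cyclopropyl ketone at CH2 and nopinone-type cleavage of the cyclobutyl ketone to the tertiary iodide), after which base recloses the cyclopropane by 3-exo-tet enolate alkylation and removes the tertiary iodide by E2 elimination, a net isomerization that frees C4 as an isopropenyl group without touching C5 or C10.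

Step 3
Reactants: 4 (1S,5S,6S)-6-methyl-5-(prop-1-en-2-yl)bicyclo[4.1.0]heptan-2-one
Product: 5 (1S,5S,6S)-6-methyl-5-[2-(4,4,5,5-tetramethyl-1,3,2-dioxaborolan-2-yl)propan-2-yl]bicyclo[4.1.0]heptan-2-one
Conditions: (IPr)CuCl (cat.), NaOt-Bu (cat.), B2pin2, MeOH, THF, rt
Reagents that add atoms: bis(pinacolato)diboron, CC1(C)OB(OC1(C)C)B1OC(C)(C)C(C)(C)O1
Why: Copper-catalyzed formal Markovnikov hydroboration of a 1,1-disubstituted alkene (borylcupration with boron on the internal carbon, then protonolysis of the primary C–Cu bond by methanol) should give the tertiary boronic ester, and no stereocentre is formed.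

Step 4
Reactants: 5 (1S,5S,6S)-6-methyl-5-[2-(4,4,5,5-tetramethyl-1,3,2-dioxaborolan-2-yl)propan-2-yl]bicyclo[4.1.0]heptan-2-one
Product: 6 tert-butyl{[(3S,4S)-3-(iodomethyl)-3-methyl-4-[2-(4,4,5,5-tetramethyl-1,3,2-dioxaborolan-2-yl)propan-2-yl]cyclohex-1-en-1-yl]oxy}dimethylsilane
Conditions: TBSOTf, Bu4NI, CH2Cl2, −20 °C → rt; then Et3N
Reagents that add atoms: tert-butyldimethylsilyl trifluoromethanesulfonate, CC(C)(C)[Si](C)(C)OS(=O)(=O)C(F)(F)F; tetrabutylammonium iodide, CCCC[N+](CCCC)(CCCC)CCCC.[I-]
Why: Silyl iodide homoconjugate opening of a cyclopropyl ketone, in which O-silylation and SN2 attack of iodide at the cyclopropane CH2 along the bond that overlaps with the carbonyl should give the neopentyl iodide (C1) and the regiodefined C8=C9 silyl enol ether with C5 and C10 unchanged.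

Step 5
Reactants: 6 tert-butyl{[(3S,4S)-3-(iodomethyl)-3-methyl-4-[2-(4,4,5,5-tetramethyl-1,3,2-dioxaborolan-2-yl)propan-2-yl]cyclohex-1-en-1-yl]oxy}dimethylsilane; 7 2-(trimethylsilyl)oxirane
Product: 9 3β-(4,4,5,5-tetramethyl-1,3,2-dioxaborolan-2-yl)-8-(tert-butyldimethylsilyloxy)-11,12-dinordrim-8-ene (5α-H/10β-CH3), via 1-borylalkene 8 (not isolated)
Conditions: 7, s-BuLi, TMEDA, Et2O, −100 °C; add 6, −100 °C → rt; then PhMe, (Me3Si)3SiH (slow addition), AIBN, 80 °C
Reagents that add atoms: 2-(trimethylsilyl)oxirane 7, C[Si](C)(C)C1CO1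
Why: The lithiated epoxysilane adds to boron of 6 and the tertiary C4 group shifts from boron to carbon with opening of the epoxide and Peterson loss of silanolate, which forms C3–C4 and leaves 1-borylalkene 8; iodine abstraction by the silyl radical then gives the neopentyl C1 radical, which attacks the CH2 terminus (C2) and the resulting α-boryl C3 radical takes a hydrogen atom from the silane. The closest known reaction types are the vinylidene homologation of boronic esters with lithiated epoxysilanes and the 6-endo cyclization of 5-substituted hex-5-enyl radicals onto vinylboronates. Ring A closes 6-endo-trig, because the 5-exo mode would have to attack the fully substituted, boron-bearing C3 next to quaternary C4. The only new stereocentre, C3, is set in the hydrogen-atom transfer: the silane should approach the chair radical axially from the α face, away from the axial 4β and 10β methyl groups, which leaves boron equatorial (3β). The trans ring fusion needs no control, since C5 and C10 are fixed in 6 with the CH2I and CMe2B groups trans. The step needs chemoselectivity of the carbenoid for boron over the iodide and the silyl enol ether, which the lack of β-hydrogens at C1, the hindered neopentyl carbon and the low temperature should secure.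

Step 6
Reactants: 9 3β-(4,4,5,5-tetramethyl-1,3,2-dioxaborolan-2-yl)-8-(tert-butyldimethylsilyloxy)-11,12-dinordrim-8-ene
Product: 10 8-(tert-butyldimethylsilyloxy)-11,12-dinordrim-8-en-3β-ol
Conditions: NaBO3·4H2O, THF/H2O, rt
Reagents that add atoms: sodium perborate (NaBO3·4H2O), O.O.O.O.[Na+].[O-]OB=O
Why: Oxidation of the C–B bond by perborate goes through a 1,2-shift from boron to oxygen with retention, so the equatorial boronate should give the 3β (3S) alcohol while the silyl enol ether survives the mildly basic medium.

Step 7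
Reactants: 10 8-(tert-butyldimethylsilyloxy)-11,12-dinordrim-8-en-3β-ol
Product: 13 3β-hydroxy-12-nordrim-9(11)-en-8-one, via Mannich base 11 (not isolated), via methiodide 12 (not isolated)
Conditions: Me2N=CH2 I (dimethylmethylideneammonium iodide), CH2Cl2, rt; then MeI, MeCN, rt; then NaHCO3 (aq), CH2Cl2, rt
Reagents that add atoms: dimethylmethylideneammonium iodide, C[N+](C)=C.[I-]
Why: Mannich reaction of the silyl enol ether with Eschenmoser's salt at C9, N-methylation and E1cB elimination (a standard α-methylenation) should place the exo-methylene group at the only α-carbon that the enol ether allows.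

Step 8
Reactants: 13 3β-hydroxy-12-nordrim-9(11)-en-8-one (two molecules)
Product: 15 3β,21α-dihydroxy-26,27-dinoronocerane-8,14-dione (9α-H and 13-H equatorial side chain), via diketone epimers 14 (not isolated)
Conditions: SmI2, HMPA, THF (concentrated), −78 °C, then t-BuOH; then NaOMe (cat.), MeOH, rt
Reagents that add atoms: none
Why: Samarium diiodide should reduce the enone to a β-carbon radical/samarium enolate that couples tail to tail at the unhindered C11 terminus (reductive hydrodimerization of an enone), and protonation followed by methoxide equilibration α to the ketones should bring C9 and its twin to the equatorial side chain (9α-H).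

Step 9
Reactants: 15 3β,21α-dihydroxy-26,27-dinoronocerane-8,14-dione
Product: 16 α-onocerin
Conditions: Ph3PCH3Br, t-BuOK (excess), PhMe, 90 °C
Reagents that add atoms: methyltriphenylphosphonium bromide, C[P+](c1ccccc1)(c1ccccc1)c1ccccc1.[Br-]
Why: Twofold Wittig methylenation of the two hindered ring B ketones with excess ylide should give both exocyclic alkenes, the free hydroxyl groups being carried as alkoxides and C9 already being in its thermodynamic configuration.

**Compound list**

1 | (1R,5R)-(+)-verbenone, (1R,5R)-4,6,6-trimethylbicyclo[3.1.1]hept-3-en-2-one | O=C1C=C(C)[C@H]2C[C@@H]1C2(C)C | starting material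
2 | 2,7,7-trimethyltricyclo[4.1.1.0(2,4)]octan-5-one, cyclopropane CH2 anti to the CMe2 bridge | O=C1[C@@H]2C[C@@H](C2(C)C)[C@]3(C)C[C@H]13 | intermediate
3 | (3R,4R)-3-(iodomethyl)-4-(2-iodopropan-2-yl)-3-methylcyclohexan-1-one | O=C1CC[C@@H](C(C)(C)I)[C@](C)(CI)C1 | intermediate
4 | (1S,5S,6S)-6-methyl-5-(prop-1-en-2-yl)bicyclo[4.1.0]heptan-2-one | O=C1CC[C@@H](C(C)=C)[C@]2(C)C[C@H]12 | intermediate
5 | (1S,5S,6S)-6-methyl-5-[2-(4,4,5,5-tetramethyl-1,3,2-dioxaborolan-2-yl)propan-2-yl]bicyclo[4.1.0]heptan-2-one | O=C1CC[C@@H](C(C)(C)B2OC(C)(C)C(C)(C)O2)[C@]3(C)C[C@H]13 | intermediate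
6 | tert-butyl{[(3S,4S)-3-(iodomethyl)-3-methyl-4-[2-(4,4,5,5-tetramethyl-1,3,2-dioxaborolan-2-yl)propan-2-yl]cyclohex-1-en-1-yl]oxy}dimethylsilane | CC(C)(C)[Si](C)(C)OC1=C[C@@](C)(CI)[C@H](C(C)(C)B2OC(C)(C)C(C)(C)O2)CC1 | intermediate
7 | 2-(trimethylsilyl)oxirane (racemic) | C[Si](C)(C)C1CO1 | starting material
8 | tert-butyl{[(3S,4S)-3-(iodomethyl)-3-methyl-4-[2-methyl-3-(4,4,5,5-tetramethyl-1,3,2-dioxaborolan-2-yl)but-3-en-2-yl]cyclohex-1-en-1-yl]oxy}dimethylsilane | CC(C)(C)[Si](C)(C)OC1=C[C@@](C)(CI)[C@H](C(C)(C)C(=C)B2OC(C)(C)C(C)(C)O2)CC1 | intermediate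
9 | 3β-(4,4,5,5-tetramethyl-1,3,2-dioxaborolan-2-yl)-8-(tert-butyldimethylsilyloxy)-11,12-dinordrim-8-ene (trans-fused, 5α-H, 10β-CH3) | CC(C)(C)[Si](C)(C)OC1=C[C@@]2(C)CC[C@H](B3OC(C)(C)C(C)(C)O3)C(C)(C)[C@@H]2CC1 | intermediate
10 | 8-(tert-butyldimethylsilyloxy)-11,12-dinordrim-8-en-3β-ol (3S, 5α-H, 10β-CH3) | CC(C)(C)[Si](C)(C)OC1=C[C@@]2(C)CC[C@H](O)C(C)(C)[C@@H]2CC1 | intermediate
11 | 11-(dimethylamino)-3β-hydroxy-12-nordriman-8-one (C9 epimers) | O=C1CC[C@H]2C(C)(C)[C@@H](O)CC[C@]2(C)C1CN(C)C | intermediate
12 | (3β-hydroxy-8-oxo-12-nordriman-11-yl)trimethylammonium iodide (C9 epimers) | O=C1CC[C@H]2C(C)(C)[C@@H](O)CC[C@]2(C)C1C[N+](C)(C)C.[I-] | intermediate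
13 | 3β-hydroxy-12-nordrim-9(11)-en-8-one, (4aR,6S,8aS)-6-hydroxy-5,5,8a-trimethyl-1-methylideneoctahydronaphthalen-2(1H)-one | O=C1CC[C@H]2C(C)(C)[C@@H](O)CC[C@]2(C)C1=C | intermediate
14 | 3β,21α-dihydroxy-26,27-dinoronocerane-8,14-dione, mixture of epimers at C9 and C13 | O=C1CC[C@H]2C(C)(C)[C@@H](O)CC[C@]2(C)C1CCC1C(=O)CC[C@H]2C(C)(C)[C@@H](O)CC[C@]12C | intermediate
15 | 3β,21α-dihydroxy-26,27-dinoronocerane-8,14-dione (C2-symmetric; 5α-H, 9α-H, 10β-CH3 in each half) | O=C1CC[C@H]2C(C)(C)[C@@H](O)CC[C@]2(C)[C@H]1CC[C@H]1C(=O)CC[C@H]2C(C)(C)[C@@H](O)CC[C@]12C | intermediate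
16 | α-onocerin, onocera-8(26),14(27)-diene-3β,21α-diol | C=C1CC[C@H]2C(C)(C)[C@@H](O)CC[C@]2(C)[C@H]1CC[C@H]1C(=C)CC[C@H]2C(C)(C)[C@@H](O)CC[C@]12C | target

**Step count and risks**

Total steps: 9. Longest linear sequence: 9 steps (from 1; compound 7 is bought).

Steps most likely to fail:

Step 5. The hindered tertiary boronic ester may take up the bulky lithiated epoxysilane too slowly, so that the carbenoid decomposes first; the C1 radical may also be reduced before the 6-endo closure. The fallback builds ring A by polar chemistry and sets out from 4. Cobalt-mediated hydrogen-atom-transfer hydrobromination (Co(acac)2, t-BuOOH, Et3SiH, TsBr) should give the tertiary bromide F1. Nickel-catalyzed reductive acylation with acetic anhydride (NiBr2·diglyme, 4,4′-di-tert-butyl-2,2′-bipyridine, Zn, MgCl2, DMA) should then form the C3–C4 bond in the tert-alkyl methyl ketone F2. Opening of the cyclopropyl ketone as in step 4 (TBSOTf, Bu4NI) should give the iodo silyl enol ether F3. Its methyl ketone has only one enolizable side; the LDA enolate (THF/HMPA) should close the C1–C2 bond by 6-exo-tet alkylation to the bicyclic 3-ketone F4. NaBH4 reduction from the α face gives the 3β-alcohol and the route is rejoined at 10.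

Step 3. The copper boryl species may attack the ketone or open the cyclopropyl ketone, and borylcupration of the hindered isopropenyl group may be slow or poorly Markovnikov-selective. The fallback avoids the alkene and sets out from the crude diiodide 3 before its base treatment. Nickel-catalyzed borylation of alkyl halides (NiBr2·diglyme, a pybox ligand, B2pin2, KOEt, DMA/i-Pr2O) is used; the ethoxide recloses the cyclopropane from the γ-iodo ketone, and the tertiary iodide, the halide class that reacts fastest in this borylation, is turned into the C–B bond. This comes back to the route at 5 without a new intermediate.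

Step 8. The enone may be reduced further to the saturated α-methyl ketone, or the samarium enolate may close by aldol addition onto the second ketone instead of leaving the open 1,6-diketone.

Further compounds
F1 | step 5 | 5-(2-bromopropan-2-yl)-6-methylbicyclo[4.1.0]heptan-2-one (ring stereocentres as in 4) | O=C1CC[C@@H](C(C)(C)Br)[C@]2(C)C[C@H]12
F2 | step 5 | 6-methyl-5-(2-methyl-3-oxobutan-2-yl)bicyclo[4.1.0]heptan-2-one (ring stereocentres as in 4) | O=C1CC[C@@H](C(C)(C)C(C)=O)[C@]2(C)C[C@H]12
F3 | step 5 | 3-{4-[(tert-butyldimethylsilyl)oxy]-2-(iodomethyl)-2-methylcyclohex-3-en-1-yl}-3-methylbutan-2-one (ring stereocentres as in 6) | CC(C)(C)[Si](C)(C)OC1=C[C@@](C)(CI)[C@H](C(C)(C)C(C)=O)CC1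
F4 | step 5 | 8-(tert-butyldimethylsilyloxy)-11,12-dinordrim-8-en-3-one (5α-H, 10β-CH3) | CC(C)(C)[Si](C)(C)OC1=C[C@@]2(C)CCC(=O)C(C)(C)[C@@H]2CC1
F0 | step 3 | none | none
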